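## Retrosynthetic overview

1. The target is an intact 2,5-dihydroxy-1,4-benzoquinone ring with one unbranched C16 chain at C3. The only strategic cut is the C3(ring)–C1'(chain) bond, which leads back to the commercial, unprotected dihydroxyquinone and a hexadecyl radical.
2. Both carbons are donors by nature: C3 is the alpha carbon of the vinylogous acid HO–C2=C3–C4=O, and C1' is the alpha carbon of heptadecanoic acid. They are therefore joined by a decarboxylative radical C–H alkylation, and the carboxyl group is a traceless activator that leaves as CO2 in the key step itself.
3. Enabling feature: the free C3–H of the six-membered quinone ring is also the beta carbon of the enone O=C1–C2=C3. A radical adding there leaves its spin on C2, between the C2–OH donor and the C1=O acceptor. C3 and C6 are equivalent by the twofold symmetry of the ring, so there is no regiochemical question.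
4. Ring order: no ring is formed. The single carbocycle is bought complete and at its final oxidation level, and no protecting group is used. The radical source, a diacyl peroxide, comes from the fatty acid in two steps.

Key step: step 3

Remark: the target has no stereocentre and is treated as the 2,5-dihydroxy-1,4-quinone tautomer written in the SMILES.

## Route

Step 1
Reactants: 1 heptadecanoic acid (margaric acid, unbranched C17 acid)
Product: 2 heptadecanoyl chloride
Conditions: (COCl)2 (1.3 equiv), DMF (cat.), CH2Cl2, 0 °C to rt, then evaporation
Reagents that add atoms: oxalyl chloride, O=C(Cl)C(=O)Cl
Why: Acid chloride formation via the Vilsmeier-type chloroiminium salt from DMF and oxalyl chloride is general for saturated fatty acids, gives only gaseous by-products and meets no other functional group or stereocentre in 1.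

Step 2
Reactants: 2 heptadecanoyl chloride (two molecules per molecule of product)
Product: 4 diheptadecanoyl peroxide, via peroxyheptadecanoic acid 3 (not isolated)
Conditions: 30% aq H2O2 (0.55 equiv), pyridine (1.1 equiv), Et2O, 0 °C
Reagents that add atoms: hydrogen peroxide, OO
Why: Two successive nucleophilic acyl substitutions on the alpha-effect nucleophile H2O2 (Schotten–Baumann-type acylation, first to peracid 3, then to 4) with pyridine at 0 °C are the standard entry to long-chain aliphatic diacyl peroxides, which are crystalline and storable cold, and no stereocentre is involved.

Step 3
Reactants: 4 diheptadecanoyl peroxide; 5 2,5-dihydroxy-1,4-benzoquinone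
Product: 8 2,5-dihydroxy-3-hexadecyl-1,4-benzoquinone, via hexadecyl radical 6 (not isolated), via ring adduct radical 7 (not isolated)
Conditions: 5 (3 equiv), 4 added in portions, AcOH, N2, 90–95 °C
Reagents that add atoms: none
Why: Thermal homolysis of the O–O bond of 4 and fast loss of CO2 give the primary, nucleophilic hexadecyl radical 6, which adds to the unsubstituted C3 of the electron-poor ring of 5 (beta carbon of the O=C1–C2=C3 enone) to give adduct radical 7 with the spin on C2 between the C2–OH and the C1 carbonyl. Radical 7 is a ketyl-like reductant that passes an electron to a further molecule of 4 (induced decomposition to heptadecanoic acid, CO2 and a new 6, so that a chain runs), and loss of the C3 proton restores the hydroxyquinone 8 at its final oxidation level. The closest known reaction type is the peroxide alkylation of hydroxy-1,4-benzoquinones and hydroxy-1,4-naphthoquinones with aliphatic diacyl peroxides, the quinone counterpart of the Minisci reaction. No ring is closed and no lasting stereocentre is formed, since the sp3 centre at C3 of 7 is flattened again on return to the quinone. The step needs C- over O-alkylation, a single site and a single alkylation: the radical path bypasses the ambident oxyanion that a hexadecyl halide would O-alkylate, C3 and C6 are the only C–H positions and are equivalent by the twofold symmetry of 5, and a threefold excess of 5 with slow addition of 4 should hold back a second attack at C6 of 8. A primary radical has no rearrangement path, so the chain should arrive unbranched, and surplus 5 (nearly insoluble in cold chloroform) and the co-formed fatty acid should be removable by filtration and chromatography or crystallisation.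

## Compound list

1 | heptadecanoic acid | CCCCCCCCCCCCCCCCC(=O)O | starting material
2 | heptadecanoyl chloride | CCCCCCCCCCCCCCCCC(=O)Cl | intermediate
3 | peroxyheptadecanoic acid (not isolated) | CCCCCCCCCCCCCCCCC(=O)OO | intermediate
4 | diheptadecanoyl peroxide | CCCCCCCCCCCCCCCCC(=O)OOC(=O)CCCCCCCCCCCCCCCC | intermediate
5 | 2,5-dihydroxy-1,4-benzoquinone | O=C1C=C(O)C(=O)C=C1O | starting material
6 | hexadecyl radical, primary (not isolated) | CCCCCCCCCCCCCCC[CH2] | intermediate
7 | ring adduct radical: hexadecyl and H on sp3 C3, spin on C2 bearing OH, racemic and transient (not isolated) | CCCCCCCCCCCCCCCCC1[C](O)C(=O)C=C(O)C1=O | intermediate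
8 | 2,5-dihydroxy-3-hexadecyl-1,4-benzoquinone (2,5-dihydroxy-3-hexadecylcyclohexa-2,5-diene-1,4-dione), achiral | CCCCCCCCCCCCCCCCC1=C(O)C(=O)C=C(O)C1=O | target

## Step count and risks

Total step count: 3. Longest linear sequence: 3 (1 to 2 to 4 to 8). Compound 5 enters as purchased.

Steps most likely to fail, riskiest first:

**1. Step 3.**
- **What may go wrong:** A second alkylation may occur at C6. Cage recombination of the radical pair and early chain termination may use up the peroxide without forming the ring–chain bond.
- **Fallback:** A polar, organocatalytic three-component reductive alkylation. It sets out from 5, which is stirred with commercial hexadecanal F1, diethyl 1,4-dihydro-2,6-dimethylpyridine-3,5-dicarboxylate (Hantzsch ester, 1 equiv) and L-proline (20 mol %) in CH2Cl2 at rt.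
- **How it runs:** Knoevenagel condensation of the nucleophilic C3 with the aldehyde should give 5-hydroxy-3-hexadecylidenecyclohex-5-ene-1,2,4-trione F2, a quinone-methide-type acceptor whose alkene geometry is not controlled and is erased again. Conjugate hydride transfer from the Hantzsch ester and enolisation bring the sequence back to the route at 8. The same bond is formed, now with matched polarity.

**2. Step 2.**
- **What may go wrong:** The acid chloride may hydrolyse at the water/ether interface, the acylation may stop at the peracid stage, or the peroxide may decompose on isolation and drying.
- **Fallback:** Avoid any isolated peroxide by a silver-catalysed persulfate decarboxylation (Minisci-type alkylation of a quinone). It sets out from 1, which is heated with 5 (excess), AgNO3 (0.2 equiv) and (NH4)2S2O8 (1.5 equiv) in MeCN/H2O at 70–75 °C.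
- **How it runs:** Ag(II) oxidises the carboxylate and loss of CO2 gives the same radical 6. This adds to 5 to give 7, and oxidation of 7 brings the sequence back at 8. This fallback makes no compound outside the list (F0).

**3. Step 1.**
- **What may go wrong:** Activation may be incomplete, moisture may lead to the anhydride, or residual oxalyl chloride and HCl may be carried over and destroy H2O2 in the next step.
- **Fallback:** Carbodiimide activation without an acyl halide. It sets out from 1, which is treated with DCC (1.05 equiv), DMAP (cat.) and 30% aq H2O2 (0.55 equiv) in CH2Cl2 at −10 to 0 °C.
- **How it runs:** O-Heptadecanoyl-N,N'-dicyclohexylisourea F3 is perhydrolysed to 3, a second F3 acylates 3, and the sequence comes back at 4 after the urea is filtered off.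

## Further compounds

F1 | step 3 | hexadecanal | CCCCCCCCCCCCCCCC=O
F2 | step 3 | 5-hydroxy-3-hexadecylidenecyclohex-5-ene-1,2,4-trione (alkene geometry undefined, not isolated) | CCCCCCCCCCCCCCCC=C1C(=O)C(=O)C=C(O)C1=O
F0 | step 2 | none | none
F3 | step 1 | O-heptadecanoyl-N,N'-dicyclohexylisourea (not isolated) | CCCCCCCCCCCCCCCCC(=O)OC(=NC1CCCCC1)NC1CCCCC1
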